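**Retrosynthetic overview**

- The route rests on the fully substituted benzylic carbon of the oxirane. It carries the arene, the epoxide oxygen and two CH2–O arms (oxirane CH2 and CH2OAc) and lies ortho to the isobutyrylated phenol oxygen, so the phenol oxygen and one arm fold back into the lactone of a benzofuran-2(3H)-one whose C3 is this carbon.
- Oxirane (closed last) ⇒ tertiary alcohol plus primary mesylate. The three esters are told apart by order: pentanoate from the start, isobutyrate on the phenol released by lactone reduction, acetate last.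
- C3–O and C3–CH2OH ⇒ 3-diazobenzofuranone 8 + 4-methoxybenzyl alcohol + formaldehyde (carbene, oxonium ylide, aldol trapping), which sets the only stereocentre.
- 8 ⇒ benzofuranone 7 (diazo transfer) ⇒ 3-hydroxybenzyl pentanoate + ethyl glyoxylate (ortho-hydroxyalkylation, deoxygenation, lactonisation).
- Ring order: benzene ring bought; temporary lactone ring closed in step 3 and opened reductively in step 7; oxirane closed in step 11.

Key step: step 5

Assumption: the facial sense that the Sc(OTf)3–N,N'-dioxide complex induces on this lactone enolate cannot be predicted with confidence, so the route is written for whichever ligand antipode (from (S)- or (R)-pipecolic acid) delivers (R)-12; formaldehyde 10 is used as the monomer generated from paraformaldehyde.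

**Route**

Step 1
Reactants: 1 3-hydroxybenzyl alcohol
Product: 2 3-hydroxybenzyl pentanoate
Conditions: vinyl pentanoate (1.5 equiv), Novozym 435 (immobilised Candida antarctica lipase B), MTBE, 40 °C
Reagents that add atoms: vinyl pentanoate, CCCCC(=O)OC=C
Why: Lipase-catalysed transesterification with an enol ester acylates the aliphatic primary hydroxyl and leaves the phenol, and is driven by tautomerisation of the released vinyl alcohol to acetaldehyde.

Step 2
Reactants: 2 3-hydroxybenzyl pentanoate; 3 ethyl glyoxylate
Product: 5 ethyl 2-hydroxy-2-[2-hydroxy-4-(pentanoyloxymethyl)phenyl]acetate (racemic), via aryloxytitanium trichloride 4 (not isolated)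
Conditions: TiCl4 (1.0 equiv), CH2Cl2, −30 °C; then freshly cracked 3, −30 to 0 °C; aq. NH4Cl
Reagents that add atoms: none
Why: Ortho-specific Friedel–Crafts hydroxyalkylation, in which the aryloxytitanium trichloride binds the glyoxylate aldehyde and delivers it through a six-membered chelate to an ortho carbon only; of the two ortho positions the one para to the CH2O-pentanoate arm is open while the other is flanked on both sides, and the new carbinol centre is racemic and is erased in step 3.

Step 3
Reactants: 5 ethyl 2-hydroxy-2-[2-hydroxy-4-(pentanoyloxymethyl)phenyl]acetate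
Product: 7 6-(pentanoyloxymethyl)benzofuran-2(3H)-one, via ethyl arylacetate 6 (not isolated)
Conditions: Et3SiH (3 equiv), TFA/CH2Cl2 1:4, 0 °C to rt; evaporate; then p-TsOH·H2O (5 mol %), PhMe, 90 °C, −EtOH
Reagents that add atoms: none
Why: Ionic hydrogenation, in which TFA ionises the benzylic hydroxyl to an ortho-quinone-methide-type cation stabilised by the free ortho phenol and Et3SiH delivers hydride to it, followed by acid-catalysed lactonisation of the phenol onto the ethyl ester to close the five-membered aryl lactone; the primary benzylic pentanoate cannot ionise and should survive.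

Step 4
Reactants: 7 6-(pentanoyloxymethyl)benzofuran-2(3H)-one
Product: 8 3-diazo-6-(pentanoyloxymethyl)benzofuran-2(3H)-one
Conditions: p-ABSA (1.2 equiv), Et3N (1.5 equiv), MeCN, 0 °C to rt
Reagents that add atoms: 4-acetamidobenzenesulfonyl azide (p-ABSA), CC(=O)Nc1ccc(cc1)S(=O)(=O)N=[N+]=[N-]
Why: Regitz diazo transfer, in which the C3 methylene between the arene and the lactone carbonyl is deprotonated by Et3N to an aromatic 2-oxidobenzofuran enolate that attacks the sulfonyl azide and fragments to the diazo lactone and the sulfonamide.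

Step 5
Reactants: 8 3-diazo-6-(pentanoyloxymethyl)benzofuran-2(3H)-one; 9 4-methoxybenzyl alcohol; 10 formaldehyde
Product: 12 (R)-3-(hydroxymethyl)-3-(4-methoxybenzyloxy)-6-(pentanoyloxymethyl)benzofuran-2(3H)-one, via oxonium ylide 11 (not isolated)
Conditions: Rh2(OAc)4 (1 mol %), Sc(OTf)3 (10 mol %), chiral pipecolic-acid-derived N,N'-dioxide ligand with 2,6-diisopropylanilide arms (11 mol %), 9 (1.2 equiv), 10 (3 equiv, THF solution from cracked paraformaldehyde), 4 Å MS, CH2Cl2, −20 °C, 8 added over 3 h
Reagents that add atoms: none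
Why: Proposed new method: Rh2(OAc)4 expels N2 from 8 to give an electrophilic carbene at C3, the hydroxyl oxygen of 9 adds to it, and the resulting oxonium ylide 11, an aromatic 2-oxidobenzofuran enolate, attacks through C3 a formaldehyde molecule bound to the chiral Sc(OTf)3–N,N'-dioxide complex (trivalent scandium) before the 1,2-proton shift can occur, so the C3–O and C3–CH2OH bonds form in one operation. The closest known reaction type is the Rh2(OAc)4-carbene oxonium-ylide aldol-type three-component trapping of 3-diazooxindoles and aryl diazoacetates with alcohols and aldehydes, together with the Sc(OTf)3–N,N'-dioxide-catalysed hydroxymethylation of 3-substituted oxindoles with formaldehyde; the aryl lactone 8 is the oxygen analogue of those substrates. No ring is closed, since both new bonds are made on the preformed lactone ring. The single new stereocentre, C3, is controlled by the scandium complex, which holds formaldehyde and is expected to engage the lactone carbonyl so that one face of the planar enolate is shielded, the ligand antipode being chosen to give (R). The step needs aldol trapping to beat plain O–H insertion, carbene dimerisation and capture by water, which slow addition of 8, Lewis-acid activation of formaldehyde, molecular sieves and low temperature should secure, while the lactone keeps the enolate flat and the phenol masked.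

Step 6
Reactants: 12 (R)-3-(hydroxymethyl)-3-(4-methoxybenzyloxy)-6-(pentanoyloxymethyl)benzofuran-2(3H)-one
Product: 13 (R)-3-(4-methoxybenzyloxy)-6-(pentanoyloxymethyl)-3-(triisopropylsilyloxymethyl)benzofuran-2(3H)-one
Conditions: TIPSOTf (1.3 equiv), 2,6-lutidine (2 equiv), CH2Cl2, −78 to 0 °C
Reagents that add atoms: triisopropylsilyl triflate, CC(C)[Si](C(C)C)(C(C)C)OS(=O)(=O)C(F)(F)F
Why: Silyl ether formation with a silyl triflate under weakly basic conditions avoids retro-aldol loss of formaldehyde from the β-hydroxy lactone, and the triisopropylsilyl group is chosen because migration of a smaller silyl group between the two CH2–O arms after step 7 would invert the stereocentre.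

Step 7
Reactants: 13 (R)-3-(4-methoxybenzyloxy)-6-(pentanoyloxymethyl)-3-(triisopropylsilyloxymethyl)benzofuran-2(3H)-one
Product: 15 3-hydroxy-4-[(2S)-1-hydroxy-2-(4-methoxybenzyloxy)-3-(triisopropylsilyloxy)propan-2-yl]benzyl pentanoate, via hydroxy aldehyde 14 (not isolated)
Conditions: NaBH4 (2.5 equiv), THF/EtOH 4:1, 0 °C to rt; aq. NH4Cl
Reagents that add atoms: none
Why: Chemoselective borohydride reduction, in which the α-alkoxy aryl lactone (an activated ester with a phenoxide leaving group) opens to the hydroxy aldehyde and is reduced on to the primary alcohol while the unactivated alkyl pentanoate should not react; the quaternary centre has no α-hydrogen and no bond to it is broken, the change of descriptor being a matter of priorities only.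

Step 8
Reactants: 15 3-hydroxy-4-[(2S)-1-hydroxy-2-(4-methoxybenzyloxy)-3-(triisopropylsilyloxy)propan-2-yl]benzyl pentanoate
Product: 16 4-[(2S)-1-hydroxy-2-(4-methoxybenzyloxy)-3-(triisopropylsilyloxy)propan-2-yl]-3-(isobutyryloxy)benzyl pentanoate
Conditions: i-PrCOCl (1.05 equiv), Et3N (1.2 equiv), CH2Cl2, −78 to −30 °C
Reagents that add atoms: isobutyryl chloride, CC(C)C(Cl)=O
Why: Chemoselective O-acylation, in which Et3N turns only the phenol (far more acidic than the neopentyl-type primary alcohol) into a nucleophilic phenoxide ion pair that takes up the acid chloride at low temperature without DMAP.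

Step 9
Reactants: 16 4-[(2S)-1-hydroxy-2-(4-methoxybenzyloxy)-3-(triisopropylsilyloxy)propan-2-yl]-3-(isobutyryloxy)benzyl pentanoate
Product: 17 3-(isobutyryloxy)-4-[(2R)-1-(methanesulfonyloxy)-2-(4-methoxybenzyloxy)-3-(triisopropylsilyloxy)propan-2-yl]benzyl pentanoate
Conditions: MsCl (1.3 equiv), Et3N (1.6 equiv), CH2Cl2, 0 °C
Reagents that add atoms: methanesulfonyl chloride, CS(Cl)(=O)=O
Why: Sulfonylation through the sulfene generated from MsCl and Et3N is fast even for the hindered neopentyl-type primary alcohol, which is the only free hydroxyl left.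

Step 10
Reactants: 17 3-(isobutyryloxy)-4-[(2R)-1-(methanesulfonyloxy)-2-(4-methoxybenzyloxy)-3-(triisopropylsilyloxy)propan-2-yl]benzyl pentanoate
Product: 18 4-[(2R)-2-hydroxy-1-(methanesulfonyloxy)-3-(triisopropylsilyloxy)propan-2-yl]-3-(isobutyryloxy)benzyl pentanoate
Conditions: DDQ (1.5 equiv), CH2Cl2/pH 7 phosphate buffer 10:1, 0 °C to rt
Reagents that add atoms: none
Why: Oxidative cleavage of the 4-methoxybenzyl ether, in which DDQ abstracts hydride from the electron-rich benzylic CH2 and water hydrolyses the oxocarbenium ion, while the esters, the mesylate and the silyl ether are inert under the buffered conditions.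

Step 11
Reactants: 18 4-[(2R)-2-hydroxy-1-(methanesulfonyloxy)-3-(triisopropylsilyloxy)propan-2-yl]-3-(isobutyryloxy)benzyl pentanoate
Product: 19 3-(isobutyryloxy)-4-[(2S)-2-(triisopropylsilyloxymethyl)oxiran-2-yl]benzyl pentanoate
Conditions: NaH (1.1 equiv), THF, 0 °C
Reagents that add atoms: none
Why: Intramolecular Williamson etherification (3-exo-tet), in which the tertiary alkoxide displaces the adjacent primary mesylate with help from the gem-disubstitution; the C–O bond at the stereocentre is not broken, so the configuration is retained.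

Step 12
Reactants: 19 3-(isobutyryloxy)-4-[(2S)-2-(triisopropylsilyloxymethyl)oxiran-2-yl]benzyl pentanoate
Product: 20 4-[(2R)-2-(hydroxymethyl)oxiran-2-yl]-3-(isobutyryloxy)benzyl pentanoate
Conditions: TBAF (1.5 equiv), AcOH (1.5 equiv), THF, 0 °C to rt
Reagents that add atoms: none
Why: Fluoride-mediated desilylation buffered with acetic acid, so that no basic alkoxide or phenoxide is present to open the oxirane, transfer the aryl ester or start a Payne rearrangement.

Step 13
Reactants: 20 4-[(2R)-2-(hydroxymethyl)oxiran-2-yl]-3-(isobutyryloxy)benzyl pentanoate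
Product: 21 4-[(2S)-2-(acetoxymethyl)oxiran-2-yl]-3-(isobutyryloxy)benzyl pentanoate (CNP0107520.1)
Conditions: Ac2O (1.5 equiv), pyridine (3 equiv), DMAP (5 mol %), CH2Cl2, 0 °C
Reagents that add atoms: acetic anhydride, CC(=O)OC(C)=O
Why: DMAP-catalysed acylation of the primary alcohol under mild, non-nucleophilic conditions that the acid- and base-sensitive aryl oxirane and the two other esters should tolerate.

**Compound list**

1 | 3-hydroxybenzyl alcohol | OCc1cccc(O)c1 | starting material
2 | 3-hydroxybenzyl pentanoate | CCCCC(=O)OCc1cccc(O)c1 | intermediate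
3 | ethyl glyoxylate | CCOC(=O)C=O | starting material
4 | [3-(pentanoyloxymethyl)phenoxy]titanium trichloride | CCCCC(=O)OCc1cccc(O[Ti](Cl)(Cl)Cl)c1 | intermediate (not isolated)
5 | ethyl 2-hydroxy-2-[2-hydroxy-4-(pentanoyloxymethyl)phenyl]acetate (racemic) | CCCCC(=O)OCc1ccc(C(O)C(=O)OCC)c(O)c1 | intermediate
6 | ethyl 2-[2-hydroxy-4-(pentanoyloxymethyl)phenyl]acetate | CCCCC(=O)OCc1ccc(CC(=O)OCC)c(O)c1 | intermediate (not isolated)
7 | 6-(pentanoyloxymethyl)benzofuran-2(3H)-one | CCCCC(=O)OCc1ccc2c(c1)OC(=O)C2 | intermediate
8 | 3-diazo-6-(pentanoyloxymethyl)benzofuran-2(3H)-one | CCCCC(=O)OCc1ccc2c(c1)OC(=O)C2=[N+]=[N-] | intermediate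
9 | 4-methoxybenzyl alcohol | COc1ccc(CO)cc1 | starting material
10 | formaldehyde (monomer from paraformaldehyde) | C=O | starting material
11 | protic oxonium ylide (lactone enolate form) from the carbene of 8 and 9 | CCCCC(=O)OCc1ccc2c(c1)OC([O-])=C2[OH+]Cc1ccc(OC)cc1 | intermediate (not isolated)
12 | (R)-3-(hydroxymethyl)-3-(4-methoxybenzyloxy)-6-(pentanoyloxymethyl)benzofuran-2(3H)-one | CCCCC(=O)OCc1ccc2c(c1)OC(=O)[C@@]2(CO)OCc1ccc(OC)cc1 | intermediate
13 | (R)-3-(4-methoxybenzyloxy)-6-(pentanoyloxymethyl)-3-(triisopropylsilyloxymethyl)benzofuran-2(3H)-one | CCCCC(=O)OCc1ccc2c(c1)OC(=O)[C@@]2(CO[Si](C(C)C)(C(C)C)C(C)C)OCc1ccc(OC)cc1 | intermediate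
14 | 3-hydroxy-4-[(2R)-2-(4-methoxybenzyloxy)-1-oxo-3-(triisopropylsilyloxy)propan-2-yl]benzyl pentanoate (in equilibrium with its lactol) | CCCCC(=O)OCc1ccc([C@@](OCc2ccc(OC)cc2)(CO[Si](C(C)C)(C(C)C)C(C)C)C=O)c(O)c1 | intermediate (not isolated)
15 | 3-hydroxy-4-[(2S)-1-hydroxy-2-(4-methoxybenzyloxy)-3-(triisopropylsilyloxy)propan-2-yl]benzyl pentanoate | CCCCC(=O)OCc1ccc([C@@](OCc2ccc(OC)cc2)(CO[Si](C(C)C)(C(C)C)C(C)C)CO)c(O)c1 | intermediate
16 | 4-[(2S)-1-hydroxy-2-(4-methoxybenzyloxy)-3-(triisopropylsilyloxy)propan-2-yl]-3-(isobutyryloxy)benzyl pentanoate | CCCCC(=O)OCc1ccc([C@@](OCc2ccc(OC)cc2)(CO[Si](C(C)C)(C(C)C)C(C)C)CO)c(OC(=O)C(C)C)c1 | intermediate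
17 | 3-(isobutyryloxy)-4-[(2R)-1-(methanesulfonyloxy)-2-(4-methoxybenzyloxy)-3-(triisopropylsilyloxy)propan-2-yl]benzyl pentanoate | CCCCC(=O)OCc1ccc([C@@](OCc2ccc(OC)cc2)(CO[Si](C(C)C)(C(C)C)C(C)C)COS(C)(=O)=O)c(OC(=O)C(C)C)c1 | intermediate
18 | 4-[(2R)-2-hydroxy-1-(methanesulfonyloxy)-3-(triisopropylsilyloxy)propan-2-yl]-3-(isobutyryloxy)benzyl pentanoate | CCCCC(=O)OCc1ccc([C@@](O)(CO[Si](C(C)C)(C(C)C)C(C)C)COS(C)(=O)=O)c(OC(=O)C(C)C)c1 | intermediate
19 | 3-(isobutyryloxy)-4-[(2S)-2-(triisopropylsilyloxymethyl)oxiran-2-yl]benzyl pentanoate | CCCCC(=O)OCc1ccc([C@@]2(CO[Si](C(C)C)(C(C)C)C(C)C)CO2)c(OC(=O)C(C)C)c1 | intermediate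
20 | 4-[(2R)-2-(hydroxymethyl)oxiran-2-yl]-3-(isobutyryloxy)benzyl pentanoate | CCCCC(=O)OCc1ccc([C@@]2(CO)CO2)c(OC(=O)C(C)C)c1 | intermediate
21 | 4-[(2S)-2-(acetoxymethyl)oxiran-2-yl]-3-(isobutyryloxy)benzyl pentanoate (CNP0107520.1) | CCCCC(=O)OCc1ccc([C@@]2(COC(C)=O)CO2)c(OC(=O)C(C)C)c1 | target

**Totals**

Total step count: 13. Longest linear sequence: 13 steps (from 1; compounds 3, 9 and 10 are bought).

**Steps most likely to fail**

1. Step 5 (proposed new method). The oxonium ylide may undergo the 1,2-proton shift (plain O–H insertion) faster than it is trapped, the alcohol may be held back as its hemiformal with formaldehyde, or face selectivity on the lactone enolate may be poor. The fallback uses known chemistry, sets out from 8 and returns at 12. Rh2(OAc)4-catalysed O–H insertion of 9 into 8 in CH2Cl2 without formaldehyde should give racemic 3-(4-methoxybenzyloxy)-6-(pentanoyloxymethyl)benzofuran-2(3H)-one F1. Base-catalysed aldol addition of its acidic C3–H to monomeric formaldehyde (catalytic DBU, THF, −40 °C) should give racemic 3-(hydroxymethyl)-3-(4-methoxybenzyloxy)-6-(pentanoyloxymethyl)benzofuran-2(3H)-one F2. Preparative chromatography on a chiral stationary phase then separates the (R)-enantiomer, which is 12, from (S)-3-(hydroxymethyl)-3-(4-methoxybenzyloxy)-6-(pentanoyloxymethyl)benzofuran-2(3H)-one F3.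

2. Step 11. Transfer of the isobutyryl group from the phenol oxygen to the tertiary alkoxide through a six-membered tetrahedral intermediate may outrun the three-membered ring closure, after which the freed phenoxide would displace the mesylate in a five-membered ring closure. The fallback sets out from 16 and returns at 19. DDQ in wet CH2Cl2 removes the 4-methoxybenzyl group from 16 to give 4-[(2S)-1,2-dihydroxy-3-(triisopropylsilyloxy)propan-2-yl]-3-(isobutyryloxy)benzyl pentanoate F4. Mitsunobu cyclodehydration (PPh3, DIAD, THF, 0 °C to rt) then activates the primary hydroxyl as its alkoxyphosphonium ion under neutral conditions, so the tertiary hydroxyl should close the oxirane to 19 without a free alkoxide being present.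

3. Step 3. Lactonisation of 5 ahead of ionisation would remove the free phenol that stabilises the benzylic cation and stall the hydride transfer, and the cation may instead alkylate a second arene. The fallback sets out from 5 and returns at 7. p-TsOH in toluene at 90 °C lactonises 5 to racemic 3-hydroxy-6-(pentanoyloxymethyl)benzofuran-2(3H)-one F5. Ac2O and pyridine convert it into racemic 3-acetoxy-6-(pentanoyloxymethyl)benzofuran-2(3H)-one F6. SmI2 (2.2 equiv, divalent samarium) in THF/MeOH at −78 °C then cleaves the α-acyloxy C–O bond by electron transfer (the known reduction of α-heterosubstituted carbonyl compounds), and protonation of the enolate gives 7.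

**Further compounds**

F1 | step 5 | 3-(4-methoxybenzyloxy)-6-(pentanoyloxymethyl)benzofuran-2(3H)-one (racemic) | CCCCC(=O)OCc1ccc2c(c1)OC(=O)C2OCc1ccc(OC)cc1
F2 | step 5 | 3-(hydroxymethyl)-3-(4-methoxybenzyloxy)-6-(pentanoyloxymethyl)benzofuran-2(3H)-one (racemic) | CCCCC(=O)OCc1ccc2c(c1)OC(=O)C2(CO)OCc1ccc(OC)cc1
F3 | step 5 | (S)-3-(hydroxymethyl)-3-(4-methoxybenzyloxy)-6-(pentanoyloxymethyl)benzofuran-2(3H)-one | CCCCC(=O)OCc1ccc2c(c1)OC(=O)[C@]2(CO)OCc1ccc(OC)cc1
F4 | step 11 | 4-[(2S)-1,2-dihydroxy-3-(triisopropylsilyloxy)propan-2-yl]-3-(isobutyryloxy)benzyl pentanoate | CCCCC(=O)OCc1ccc([C@@](O)(CO[Si](C(C)C)(C(C)C)C(C)C)CO)c(OC(=O)C(C)C)c1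
F5 | step 3 | 3-hydroxy-6-(pentanoyloxymethyl)benzofuran-2(3H)-one (racemic) | CCCCC(=O)OCc1ccc2c(c1)OC(=O)C2O
F6 | step 3 | 3-acetoxy-6-(pentanoyloxymethyl)benzofuran-2(3H)-one (racemic) | CCCCC(=O)OCc1ccc2c(c1)OC(=O)C2OC(C)=O
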